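**Strategy.** All three drimane units come from one monomer, so everything rests on one disconnection of its trans-decalin: the ring-fusion bond C5–C10 and the ring B bond C8–C9. The feature exploited is the quaternary, methyl-bearing C10, flanked by C5 and by C9 (which carries C11). A single intramolecular Diels–Alder reaction forms both bonds, closes rings A and B and sets C5, C8, C9 and C10 under control of C4. Its precursor is an acyclic 1,7,9-decatriene: an (E)-3-methyl enoate (C9=C10) tied through C1–C4 to an (E,E)-1-silyloxy diene (C5–C8), with quaternary C4, made from a Sharpless epoxide, as the only stereocentre.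

Key step: step 9

Remark: drimane numbering is used.
- C11 is the CH2O on C9, C12 the exocyclic methylene carbon on C8, and C15 the equatorial 4α-CH2O.
- All decalins have 5α-H, 10β-CH3 and 4β-CH3. Compounds without C12 are named as 12-nordrimanes.
- In the side chain, C2′ is the ether carbon (α-carboxyl), C3′ carries the central carboxyl, and CH2CO2 is the terminal carboxyl.
- The units are A (free central acid), B, and C (free 15-OH).
- TBS = tert-butyldimethylsilyl; TBDPS = tert-butyldiphenylsilyl.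

**Step 1**
Reactants: 1 hepta-1,6-diyne
Product: 3 dimethyl (2E,7E)-3,7-dimethylnona-2,7-dienedioate, via bis(alkenyl)alane 2 (not isolated)
Conditions: AlMe3, Cp2ZrCl2 (cat.), CH2Cl2, 0 °C to rt; then ClCO2Me, 0 °C to rt
Reagents that add atoms: trimethylaluminium C[Al](C)C; methyl chloroformate COC(=O)Cl
Why: Negishi carboalumination adds methyl and aluminium syn to each terminal alkyne with the metal at the terminus, and acylation of the alkenyl–aluminium bonds proceeds with retention, so both trisubstituted enoates should form as (E) isomers.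

**Step 2**
Reactants: 3 dimethyl (2E,7E)-3,7-dimethylnona-2,7-dienedioate
Product: 4 methyl (2E,7E)-9-hydroxy-3,7-dimethylnona-2,7-dienoate
Conditions: iBu2AlH (2 equiv), CH2Cl2, −78 °C; Rochelle salt; recovered 3 recycled
Reagents that add atoms: none
Why: Statistical 1,2-reduction (DIBAL-H reduction) of one of two equivalent, remote enoate esters, in which diester, hydroxy ester and diol differ enough in polarity to be separated.

**Step 3**
Reactants: 4 methyl (2E,7E)-9-hydroxy-3,7-dimethylnona-2,7-dienoate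
Product: 5 methyl (2E)-6-[(2S,3S)-3-(hydroxymethyl)-2-methyloxiran-2-yl]-3-methylhex-2-enoate
Conditions: Ti(OiPr)4 (cat.), L-(+)-diethyl tartrate (cat.), tBuOOH, 4 Å MS, CH2Cl2, −20 °C
Reagents that add atoms: tert-butyl hydroperoxide CC(C)(C)OO
Why: In this Sharpless asymmetric epoxidation only the allylic-alcohol alkene is activated (the enoate is inert), and L-(+)-tartrate should give the (2S,3S)-epoxide as with other (E)-3-methylalk-2-en-1-ols, which fixes the configuration later carried into C4.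

**Step 4**
Reactants: 5 epoxy alcohol
Product: 6 methyl (2E)-6-[(2S,3S)-3-{[(tert-butyldiphenylsilyl)oxy]methyl}-2-methyloxiran-2-yl]-3-methylhex-2-enoate
Conditions: TBDPSCl, imidazole, CH2Cl2, rt
Reagents that add atoms: tert-butyldiphenylsilyl chloride CC(C)(C)[Si](Cl)(c1ccccc1)c1ccccc1
Why: Routine silyl ether formation, whose bulky group lowers the basicity of this oxygen for step 5 and later serves as the large substituent on C4.

**Step 5**
Reactants: 6 epoxy silyl ether
Product: 7 methyl (2E,7S)-7-{[(tert-butyldiphenylsilyl)oxy]methyl}-3,7-dimethyl-8-oxooct-2-enoate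
Conditions: MeAl(OAr)2 (2.2 equiv; Ar = 4-bromo-2,6-di-tert-butylphenyl, from AlMe3 + 2 ArOH), CH2Cl2, −78 to −40 °C
Reagents that add atoms: none
Why: In this organoaluminium-promoted epoxy silyl ether rearrangement (semipinacol-type 1,2-shift, established for epoxygeranyl-type silyl ethers) the bulky Lewis acid opens the epoxide at its tertiary carbon and favours migration of the silyloxymethyl group over hydride, anti to the leaving oxygen, so the epoxide configuration passes with inversion into quaternary C4, while one equivalent of the reagent is given up to the enoate carbonyl.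

**Step 6**
Reactants: 7 aldehyde; 8 [2-(1,3-dioxolan-2-yl)ethyl]triphenylphosphonium bromide
Product: 10 methyl (2E,7R,8Z)-7-{[(tert-butyldiphenylsilyl)oxy]methyl}-10-(1,3-dioxolan-2-yl)-3,7-dimethyldeca-2,8-dienoate, via phosphorus ylide 9 (not isolated)
Conditions: 8, NaN(SiMe3)2, THF, 0 °C; then 7, −78 °C to rt
Reagents that add atoms: none
Why: In this Wittig olefination the unstabilised ylide attacks the non-enolisable neopentyl aldehyde much faster than the enoate, and the (Z) geometry is of no consequence because step 7 erases it.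

**Step 7**
Reactants: 10 (Z)-alkenyl acetal
Product: 12 methyl (2E,7R,9E)-7-{[(tert-butyldiphenylsilyl)oxy]methyl}-3,7-dimethyl-11-oxoundeca-2,9-dienoate, via (Z)-β,γ-unsaturated aldehyde 11 (not isolated)
Conditions: 1 M HCl, THF, 45 °C; then DBU (cat.), CH2Cl2, rt
Reagents that add atoms: water O
Why: Acid hydrolysis of the acetal followed by base-catalysed conjugation moves the double bond to C6=C7, giving the thermodynamically favoured (E)-enal, and the TBDPS ether and the enoate tolerate both stages.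

**Step 8**
Reactants: 12 (E)-enal
Product: 13 methyl (2E,7R,8E,10E)-11-[(tert-butyldimethylsilyl)oxy]-7-{[(tert-butyldiphenylsilyl)oxy]methyl}-3,7-dimethylundeca-2,8,10-trienoate
Conditions: TBSOTf, Et3N, Et2O, 0 °C; Et3N-deactivated silica
Reagents that add atoms: tert-butyldimethylsilyl triflate CC(C)(C)[Si](C)(C)OS(=O)(=O)C(F)(F)F
Why: In this soft enolisation (O-silylation, then γ-deprotonation at C5) the s-trans enal should give the (E)-enol ether and the bulk of C4 should force the new C5=C6 bond to be (E), while the less basic ester is not silylated.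

**Step 9**
Reactants: 13 silyloxy trienoate
Product: 14 methyl 8β-[(tert-butyldimethylsilyl)oxy]-15-[(tert-butyldiphenylsilyl)oxy]-12-nordrim-6-en-11-oate (9α-H)
Conditions: PhMe (0.01 M), BHT (cat.), sealed base-washed tube, 185 °C
Reagents that add atoms: none
Why: Concerted, suprafacial thermal [4+2] cycloaddition, i.e. the known intramolecular Diels–Alder reaction of 1,7,9-decatrienoates to decalins, used here at the hindered end of its scope because C10 becomes quaternary beside quaternary C4. The C8 silyloxy donor raises the diene HOMO and places its largest coefficient on C5, which meets the enoate β-carbon C10, so the electronic preference and the tether demand the same C5–C10 and C8–C9 bonds. Ring B (C5–C6–C7–C8–C9–C10) closes by the cycloaddition itself, and ring A (C10–C1–C2–C3–C4–C5) closes in the fused mode as the C1–C4 tether folds into a chair while C5–C10 forms. C9 and C10 are linked by the (E)-enoate geometry (C11 and the C10 methyl cis), C8 and C5 by the (E,E)-diene geometry (silyloxy group and C4 cis), and C5 versus C10 by the transition state with ester endo and tether exo, which gives the trans fusion with 5α-H, 8β-O, 9α-H and 10β-methyl. The absolute sense comes from C4, because the site anti to the forming C5–C10 bond (future equatorial) accommodates CH2OTBDPS, while the crowded site beside the incoming C10 methyl (future axial) accepts only the methyl group. The step thus needs trans (endo) and π-facial selectivity, secured by the (E)-ester, the chair tether and the size gap at C4, whereas leakage at C8 or C9 is harmless since both centres are erased in enone 20; dilution, BHT and base-washed glass protect the dienol ether.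

**Step 10**
Reactants: 14 cycloadduct
Product: 15 methyl 8β-[(tert-butyldimethylsilyl)oxy]-15-[(tert-butyldiphenylsilyl)oxy]-12-nordriman-11-oate
Conditions: H2 (1 atm), Pd/C, EtOAc, rt
Reagents that add atoms: none
Why: Catalytic hydrogenation of the only alkene (cis-disubstituted C6=C7), run in a neutral aprotic solvent in which allylic silyl ethers resist hydrogenolysis.

**Step 11**
Reactants: 15 saturated ester
Product: 16 8β-[(tert-butyldimethylsilyl)oxy]-15-[(tert-butyldiphenylsilyl)oxy]-12-nordriman-11-ol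
Conditions: LiAlH4, Et2O, 0 °C
Reagents that add atoms: none
Why: Hydride reduction of the ester to the primary alcohol, which both silyl ethers survive and which leaves C9 unchanged.

**Step 12**
Reactants: 16 11-alcohol
Product: 17 8β-[(tert-butyldimethylsilyl)oxy]-15-[(tert-butyldiphenylsilyl)oxy]-12-nordriman-11-yl acetate
Conditions: Ac2O, pyridine, DMAP (cat.), CH2Cl2, rt
Reagents that add atoms: acetic anhydride CC(=O)OC(C)=O
Why: DMAP-catalysed acetylation turns C11–O into the leaving group needed in step 14.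

**Step 13**
Reactants: 17 acetate
Product: 18 15-[(tert-butyldiphenylsilyl)oxy]-8β-hydroxy-12-nordriman-11-yl acetate
Conditions: 48% aq. HF, MeCN, 0 °C to rt
Reagents that add atoms: none
Why: Selective protic desilylation, in which the TBS ether is cleaved far faster than the acid-robust TBDPS ether and the acetate is untouched.

**Step 14**
Reactants: 18 8β-alcohol
Product: 20 15-[(tert-butyldiphenylsilyl)oxy]-12-nordrim-9(11)-en-8-one, via β-acetoxy ketone 19 (not isolated)
Conditions: Dess–Martin periodinane, CH2Cl2, rt; then DBU, 0 °C to rt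
Reagents that add atoms: none
Why: Dess–Martin oxidation of the strained axial alcohol followed by E1cB loss of acetate gives the exocyclic enone, the only conjugated alkene possible next to quaternary C10.

**Step 15**
Reactants: 21 (R)-malic acid
Product: 23 (3R)-3-hydroxy-4-methoxy-4-oxobutanoic acid (1-methyl hydrogen (R)-malate), via O-trifluoroacetyl anhydride 22 (not isolated)
Conditions: (CF3CO)2O, 0 °C to rt, evaporate; then MeOH, rt
Reagents that add atoms: methanol CO
Why: Cyclic anhydride formation followed by regioselective methanolysis at the carbonyl next to the electron-withdrawing acyloxy group, in which excess methanol also removes the trifluoroacetate and C2′ is not touched.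

**Step 16**
Reactants: 23 1-methyl hydrogen (R)-malate
Product: 24 4-tert-butyl 1-methyl (2R)-2-hydroxybutanedioate
Conditions: tBuOC(=NH)CCl3, CH2Cl2/cyclohexane, rt
Reagents that add atoms: tert-butyl 2,2,2-trichloroacetimidate CC(C)(C)OC(=N)C(Cl)(Cl)Cl
Why: In this trichloroacetimidate esterification the carboxylic acid itself activates the imidate and captures the tert-butyl group, whereas the weakly nucleophilic α-hydroxy ester OH stays free.

**Step 17**
Reactants: 24 mixed malate
Product: 26 4-tert-butyl 1-methyl (2R,3S)-2-hydroxy-3-(prop-2-en-1-yl)butanedioate, via dilithium alkoxide enolate 25 (not isolated)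
Conditions: LiN(SiMe3)2 (2.2 equiv), THF, −78 to −20 °C; then allyl bromide, −78 to −10 °C; AcOH
Reagents that add atoms: allyl bromide C=CCBr
Why: In this Fráter–Seebach alkylation the chelated alkoxide enolate of the tert-butyl ester is attacked anti to the C2′ carboxyl substituent, which sets C3′ as (S).

**Step 18**
Reactants: 20 enone; 26 hydroxy diester
Product: 27 4-tert-butyl 1-methyl (2R,3S)-2-({15-[(tert-butyldiphenylsilyl)oxy]-8-oxo-12-nordriman-11-yl}oxy)-3-(prop-2-en-1-yl)butanedioate (9α-H)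
Conditions: 26 (1.5 equiv), KN(SiMe3)2 (0.15 equiv), PhMe, −30 to 0 °C; AcOH
Reagents that add atoms: none
Why: In this base-catalysed oxa-Michael addition the alkoxide of the fairly acidic α-hydroxy ester adds to the unhindered C11 terminus, further 26 reprotonates the ketone enolate so the chain continues, protonation and equilibration at C9 place CH2OR equatorial, and carrying the third carboxyl as an allyl group rules out γ-lactonisation of the nucleophile.

**Step 19**
Reactants: 27 keto ether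
Product: 29 keto acid: O2′-{15-[(tert-butyldiphenylsilyl)oxy]-8-oxo-12-nordriman-11-yl} (2′R,3′S)-isocitrate, α-methyl central-tert-butyl diester, free terminal CO2H, via aldehyde 28 (not isolated)
Conditions: O3, CH2Cl2, −78 °C; PPh3; then NaClO2, NaH2PO4, 2-methyl-2-butene, tBuOH/H2O, rt
Reagents that add atoms: ozone [O-][O+]=O; sodium chlorite [Na+].[O-]Cl=O
Why: Ozonolysis of the only alkene followed by Pinnick oxidation unveils the terminal carboxyl before any exocyclic methylene exists, under conditions that do not enolise C9 or C3′.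

**Step 20**
Reactants: 29 keto acid
Product: 30 keto triester: α-methyl central-tert-butyl terminal-allyl isocitrate ether of the 8-oxo-12-nordrimane
Conditions: allyl bromide, KHCO3, DMF, rt
Reagents that add atoms: allyl bromide C=CCBr
Why: Carboxylate O-alkylation with a base too weak to trigger retro-Michael cleavage of the β-alkoxy ketone.

**Step 21**
Reactants: 30 keto triester
Product: 31 monomer for units B and C: α-methyl central-tert-butyl terminal-allyl (2′R,3′S)-isocitrate, O2′-{15-[(tert-butyldiphenylsilyl)oxy]drim-8(12)-en-11-yl} ether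
Conditions: Zn, CH2Br2, TiCl4 (pre-aged in THF), CH2Cl2, 0 °C to rt
Reagents that add atoms: dibromomethane BrCBr
Why: In this Takai–Lombardo methylenation the non-basic gem-dimetallic reagent converts ketones but not esters, so C9 is not epimerised and the β-alkoxy group is not eliminated.

**Step 22**
Reactants: 31 monomer
Product: 33 monomer acid (free central CO2H, terminal allyl ester, 15-OTBDPS), via trimethylsilyl ester 32 (not isolated)
Conditions: TMSOTf, 2,6-lutidine, CH2Cl2, 0 °C; then pH 4 buffer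
Reagents that add atoms: none
Why: Silyl triflate-mediated tert-butyl ester cleavage under buffered conditions spares the exocyclic alkene, the allyl and methyl esters and the TBDPS ether, and the silyl ester hydrolyses on work-up.

**Step 23**
Reactants: 29 keto acid
Product: 34 keto triester: α-methyl central-tert-butyl terminal-methyl isocitrate ether of the 8-oxo-12-nordrimane
Conditions: MeI, KHCO3, DMF, rt
Reagents that add atoms: iodomethane CI
Why: Carboxylate O-alkylation as in step 20 installs the terminal methyl ester of unit A.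

**Step 24**
Reactants: 34 keto triester
Product: 35 α-methyl central-tert-butyl terminal-methyl (2′R,3′S)-isocitrate, O2′-{15-[(tert-butyldiphenylsilyl)oxy]drim-8(12)-en-11-yl} ether
Conditions: Zn, CH2Br2, TiCl4 (pre-aged in THF), CH2Cl2, 0 °C to rt
Reagents that add atoms: dibromomethane BrCBr
Why: Takai–Lombardo methylenation with the same ketone-over-ester selectivity and freedom from enolisation as in step 21.

**Step 25**
Reactants: 35 silyl ether
Product: 36 unit A alcohol: α-methyl central-tert-butyl terminal-methyl (2′R,3′S)-isocitrate, O2′-(15-hydroxydrim-8(12)-en-11-yl) ether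
Conditions: HF·pyridine, pyridine, THF, 0 °C to rt
Reagents that add atoms: none
Why: Buffered fluoride desilylation avoids the basic conditions that could enolise C3′.

**Step 26**
Reactants: 33 monomer acid; 36 unit A alcohol
Product: 37 protected dimer B–A (central carboxyl of B esterified with 15-O of A; B: 15-OTBDPS, terminal allyl ester; A: central tert-butyl ester, terminal methyl ester)
Conditions: 2-methyl-6-nitrobenzoic anhydride, DMAP, Et3N, CH2Cl2, rt
Reagents that add atoms: none
Why: Shiina esterification, a mixed-anhydride/DMAP acyl transfer made for hindered acid and alcohol pairs, runs at room temperature, which should keep C3′ intact.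

**Step 27**
Reactants: 37 protected dimer
Product: 38 dimer alcohol (free 15-OH on unit B)
Conditions: HF·pyridine, pyridine, THF, 0 °C to rt
Reagents that add atoms: none
Why: Buffered fluoride desilylation as in step 25, to which allyl, methyl and tert-butyl esters and both alkenes are inert.

**Step 28**
Reactants: 33 monomer acid; 38 dimer alcohol
Product: 39 protected trimer C–B–A (C: 15-OTBDPS; B and C: terminal allyl esters; A: central tert-butyl ester, terminal methyl ester)
Conditions: 2-methyl-6-nitrobenzoic anhydride, DMAP, Et3N, CH2Cl2, rt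
Reagents that add atoms: none
Why: A second Shiina esterification at a site whose local environment is the same as in step 26.

**Step 29**
Reactants: 39 protected trimer
Product: 41 bis(allyl) ester of the target (free 15-OH on C, free central CO2H on A), via trimethylsilyl ester 40 (not isolated)
Conditions: TMSOTf, 2,6-lutidine, CH2Cl2, 0 °C; then HF·pyridine, THF, 0 °C to rt
Reagents that add atoms: none
Why: Buffered silyl triflate cleavage of the tert-butyl ester followed in the same flask by fluoride desilylation of the silyl ester and the TBDPS ether, both stages being free of strong acid so that the three exocyclic alkenes should not migrate.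

**Step 30**
Reactants: 41 bis(allyl) ester
Product: 42 target
Conditions: Pd(PPh3)4 (cat.), morpholine, THF, rt; dilute citric acid
Reagents that add atoms: none
Why: In this Tsuji–Trost deallylation zerovalent palladium ionises only the two allyl esters and morpholine traps the allyl groups, under neutral conditions that leave every ester link, alkene and stereocentre untouched.

**Compound list**

1 | hepta-1,6-diyne | C#CCCCC#C | starting material
2 | (1E,6E)-bis(dimethylalumino)-2,6-dimethylhepta-1,6-diene | C[Al](C)/C=C(\C)CCC/C(C)=C/[Al](C)C | intermediate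
3 | dimethyl (2E,7E)-3,7-dimethylnona-2,7-dienedioate | COC(=O)/C=C(\C)CCC/C(C)=C/C(=O)OC | intermediate
4 | methyl (2E,7E)-9-hydroxy-3,7-dimethylnona-2,7-dienoate | COC(=O)/C=C(\C)CCC/C(C)=C/CO | intermediate
5 | methyl (2E)-6-[(2S,3S)-3-(hydroxymethyl)-2-methyloxiran-2-yl]-3-methylhex-2-enoate | COC(=O)/C=C(\C)CCC[C@]1(C)O[C@H]1CO | intermediate
6 | TBDPS ether of 5 | COC(=O)/C=C(\C)CCC[C@]1(C)O[C@H]1CO[Si](c2ccccc2)(c2ccccc2)C(C)(C)C | intermediate
7 | methyl (2E,7S)-7-(TBDPS-oxymethyl)-3,7-dimethyl-8-oxooct-2-enoate | COC(=O)/C=C(\C)CCC[C@@](C)(CO[Si](c1ccccc1)(c1ccccc1)C(C)(C)C)C=O | intermediate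
8 | [2-(1,3-dioxolan-2-yl)ethyl]triphenylphosphonium bromide | [Br-].C1COC(CC[P+](c2ccccc2)(c2ccccc2)c2ccccc2)O1 | starting material
9 | [2-(1,3-dioxolan-2-yl)ethylidene]triphenylphosphorane | C1COC(CC=P(c2ccccc2)(c2ccccc2)c2ccccc2)O1 | intermediate
10 | methyl (2E,7R,8Z)-7-(TBDPS-oxymethyl)-10-(1,3-dioxolan-2-yl)-3,7-dimethyldeca-2,8-dienoate | COC(=O)/C=C(\C)CCC[C@@](C)(CO[Si](c1ccccc1)(c1ccccc1)C(C)(C)C)/C=C\CC1OCCO1 | intermediate
11 | methyl (2E,7R,8Z)-7-(TBDPS-oxymethyl)-3,7-dimethyl-11-oxoundeca-2,8-dienoate | COC(=O)/C=C(\C)CCC[C@@](C)(CO[Si](c1ccccc1)(c1ccccc1)C(C)(C)C)/C=C\CC=O | intermediate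
12 | methyl (2E,7R,9E)-7-(TBDPS-oxymethyl)-3,7-dimethyl-11-oxoundeca-2,9-dienoate | COC(=O)/C=C(\C)CCC[C@@](C)(CO[Si](c1ccccc1)(c1ccccc1)C(C)(C)C)C/C=C/C=O | intermediate
13 | methyl (2E,7R,8E,10E)-11-(TBS-oxy)-7-(TBDPS-oxymethyl)-3,7-dimethylundeca-2,8,10-trienoate | COC(=O)/C=C(\C)CCC[C@@](C)(CO[Si](c1ccccc1)(c1ccccc1)C(C)(C)C)/C=C/C=C/O[Si](C)(C)C(C)(C)C | intermediate
14 | methyl 8β-(TBS-oxy)-15-(TBDPS-oxy)-12-nordrim-6-en-11-oate | COC(=O)[C@H]1[C@@H](O[Si](C)(C)C(C)(C)C)C=C[C@H]2[C@](C)(CO[Si](c3ccccc3)(c3ccccc3)C(C)(C)C)CCC[C@]12C | intermediate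
15 | methyl 8β-(TBS-oxy)-15-(TBDPS-oxy)-12-nordriman-11-oate | COC(=O)[C@H]1[C@@H](O[Si](C)(C)C(C)(C)C)CC[C@H]2[C@](C)(CO[Si](c3ccccc3)(c3ccccc3)C(C)(C)C)CCC[C@]12C | intermediate
16 | 8β-(TBS-oxy)-15-(TBDPS-oxy)-12-nordriman-11-ol | OC[C@H]1[C@@H](O[Si](C)(C)C(C)(C)C)CC[C@H]2[C@](C)(CO[Si](c3ccccc3)(c3ccccc3)C(C)(C)C)CCC[C@]12C | intermediate
17 | 8β-(TBS-oxy)-15-(TBDPS-oxy)-12-nordriman-11-yl acetate | CC(=O)OC[C@H]1[C@@H](O[Si](C)(C)C(C)(C)C)CC[C@H]2[C@](C)(CO[Si](c3ccccc3)(c3ccccc3)C(C)(C)C)CCC[C@]12C | intermediate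
18 | 15-(TBDPS-oxy)-8β-hydroxy-12-nordriman-11-yl acetate | CC(=O)OC[C@H]1[C@@H](O)CC[C@H]2[C@](C)(CO[Si](c3ccccc3)(c3ccccc3)C(C)(C)C)CCC[C@]12C | intermediate
19 | 15-(TBDPS-oxy)-8-oxo-12-nordriman-11-yl acetate | CC(=O)OC[C@H]1C(=O)CC[C@H]2[C@](C)(CO[Si](c3ccccc3)(c3ccccc3)C(C)(C)C)CCC[C@]12C | intermediate
20 | 15-(TBDPS-oxy)-12-nordrim-9(11)-en-8-one | C=C1C(=O)CC[C@H]2[C@](C)(CO[Si](c3ccccc3)(c3ccccc3)C(C)(C)C)CCC[C@]12C | intermediate
21 | (R)-malic acid | O[C@@H](C(=O)O)CC(=O)O | starting material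
22 | (R)-O-trifluoroacetylmalic anhydride | O=C1C[C@@H](OC(=O)C(F)(F)F)C(=O)O1 | intermediate
23 | (3R)-3-hydroxy-4-methoxy-4-oxobutanoic acid | O[C@@H](C(=O)OC)CC(=O)O | intermediate
24 | 4-tert-butyl 1-methyl (2R)-2-hydroxybutanedioate | O[C@@H](C(=O)OC)CC(=O)OC(C)(C)C | intermediate
25 | dilithium alkoxide enolate of 24 | [Li+].[Li+].[O-][C@@H](C(=O)OC)/C=C(\[O-])OC(C)(C)C | intermediate
26 | 4-tert-butyl 1-methyl (2R,3S)-2-hydroxy-3-(prop-2-en-1-yl)butanedioate | O[C@@H](C(=O)OC)[C@H](CC=C)C(=O)OC(C)(C)C | intermediate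
27 | oxa-Michael adduct (8-ketone, 3′-allyl) | O=C1CC[C@H]2[C@](C)(CO[Si](c3ccccc3)(c3ccccc3)C(C)(C)C)CCC[C@]2(C)[C@H]1CO[C@@H](C(=O)OC)[C@H](CC=C)C(=O)OC(C)(C)C | intermediate
28 | keto aldehyde (3′-CH2CHO) | O=C1CC[C@H]2[C@](C)(CO[Si](c3ccccc3)(c3ccccc3)C(C)(C)C)CCC[C@]2(C)[C@H]1CO[C@@H](C(=O)OC)[C@H](CC=O)C(=O)OC(C)(C)C | intermediate
29 | keto acid (free terminal CO2H) | O=C1CC[C@H]2[C@](C)(CO[Si](c3ccccc3)(c3ccccc3)C(C)(C)C)CCC[C@]2(C)[C@H]1CO[C@@H](C(=O)OC)[C@H](CC(=O)O)C(=O)OC(C)(C)C | intermediate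
30 | keto triester (terminal allyl) | O=C1CC[C@H]2[C@](C)(CO[Si](c3ccccc3)(c3ccccc3)C(C)(C)C)CCC[C@]2(C)[C@H]1CO[C@@H](C(=O)OC)[C@H](CC(=O)OCC=C)C(=O)OC(C)(C)C | intermediate
31 | monomer for units B and C | C=C1CC[C@H]2[C@](C)(CO[Si](c3ccccc3)(c3ccccc3)C(C)(C)C)CCC[C@]2(C)[C@H]1CO[C@@H](C(=O)OC)[C@H](CC(=O)OCC=C)C(=O)OC(C)(C)C | intermediate
32 | central trimethylsilyl ester of 33 | C=C1CC[C@H]2[C@](C)(CO[Si](c3ccccc3)(c3ccccc3)C(C)(C)C)CCC[C@]2(C)[C@H]1CO[C@@H](C(=O)OC)[C@H](CC(=O)OCC=C)C(=O)O[Si](C)(C)C | intermediate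
33 | monomer acid (free central CO2H) | C=C1CC[C@H]2[C@](C)(CO[Si](c3ccccc3)(c3ccccc3)C(C)(C)C)CCC[C@]2(C)[C@H]1CO[C@@H](C(=O)OC)[C@H](CC(=O)OCC=C)C(=O)O | intermediate
34 | keto triester (terminal methyl) | O=C1CC[C@H]2[C@](C)(CO[Si](c3ccccc3)(c3ccccc3)C(C)(C)C)CCC[C@]2(C)[C@H]1CO[C@@H](C(=O)OC)[C@H](CC(=O)OC)C(=O)OC(C)(C)C | intermediate
35 | unit A silyl ether | C=C1CC[C@H]2[C@](C)(CO[Si](c3ccccc3)(c3ccccc3)C(C)(C)C)CCC[C@]2(C)[C@H]1CO[C@@H](C(=O)OC)[C@H](CC(=O)OC)C(=O)OC(C)(C)C | intermediate
36 | unit A alcohol | C=C1CC[C@H]2[C@](C)(CO)CCC[C@]2(C)[C@H]1CO[C@@H](C(=O)OC)[C@H](CC(=O)OC)C(=O)OC(C)(C)C | intermediate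
37 | protected dimer B–A | C=C1CC[C@H]2[C@](C)(COC(=O)[C@@H](CC(=O)OCC=C)[C@@H](OC[C@H]3C(=C)CC[C@H]4[C@](C)(CO[Si](c5ccccc5)(c5ccccc5)C(C)(C)C)CCC[C@]34C)C(=O)OC)CCC[C@]2(C)[C@H]1CO[C@@H](C(=O)OC)[C@H](CC(=O)OC)C(=O)OC(C)(C)C | intermediate
38 | dimer alcohol | C=C1CC[C@H]2[C@](C)(COC(=O)[C@@H](CC(=O)OCC=C)[C@@H](OC[C@H]3C(=C)CC[C@H]4[C@](C)(CO)CCC[C@]34C)C(=O)OC)CCC[C@]2(C)[C@H]1CO[C@@H](C(=O)OC)[C@H](CC(=O)OC)C(=O)OC(C)(C)C | intermediate
39 | protected trimer C–B–A | C=C1CC[C@H]2[C@](C)(COC(=O)[C@@H](CC(=O)OCC=C)[C@@H](OC[C@H]3C(=C)CC[C@H]4[C@](C)(COC(=O)[C@@H](CC(=O)OCC=C)[C@@H](OC[C@H]5C(=C)CC[C@H]6[C@](C)(CO[Si](c7ccccc7)(c7ccccc7)C(C)(C)C)CCC[C@]56C)C(=O)OC)CCC[C@]34C)C(=O)OC)CCC[C@]2(C)[C@H]1CO[C@@H](C(=O)OC)[C@H](CC(=O)OC)C(=O)OC(C)(C)C | intermediate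
40 | trimer, central trimethylsilyl ester on unit A | C=C1CC[C@H]2[C@](C)(COC(=O)[C@@H](CC(=O)OCC=C)[C@@H](OC[C@H]3C(=C)CC[C@H]4[C@](C)(COC(=O)[C@@H](CC(=O)OCC=C)[C@@H](OC[C@H]5C(=C)CC[C@H]6[C@](C)(CO[Si](c7ccccc7)(c7ccccc7)C(C)(C)C)CCC[C@]56C)C(=O)OC)CCC[C@]34C)C(=O)OC)CCC[C@]2(C)[C@H]1CO[C@@H](C(=O)OC)[C@H](CC(=O)OC)C(=O)O[Si](C)(C)C | intermediate
41 | bis(allyl) ester of the target | C=C1CC[C@H]2[C@](C)(COC(=O)[C@@H](CC(=O)OCC=C)[C@@H](OC[C@H]3C(=C)CC[C@H]4[C@](C)(COC(=O)[C@@H](CC(=O)OCC=C)[C@@H](OC[C@H]5C(=C)CC[C@H]6[C@](C)(CO)CCC[C@]56C)C(=O)OC)CCC[C@]34C)C(=O)OC)CCC[C@]2(C)[C@H]1CO[C@@H](C(=O)OC)[C@H](CC(=O)OC)C(=O)O | intermediate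
42 | target | C=C1CC[C@H]2[C@](C)(COC(=O)[C@@H](CC(=O)O)[C@@H](OC[C@H]3C(=C)CC[C@H]4[C@](C)(COC(=O)[C@@H](CC(=O)O)[C@@H](OC[C@H]5C(=C)CC[C@H]6[C@](C)(CO)CCC[C@]56C)C(=O)OC)CCC[C@]34C)C(=O)OC)CCC[C@]2(C)[C@H]1CO[C@@H](C(=O)OC)[C@H](CC(=O)OC)C(=O)O | target

**Step count.** Total: 30 steps. Longest linear sequence: 24 steps (1–14, 18, 19, 20–22 or 23–25, 26–30).

**Steps most likely to fail**

**Step 9.**
- Risk: the cycloaddition may be slower than the thermal decay of the dienol silyl ether. At the temperature needed, leakage through the cis-fused or the wrong-face transition state may also grow.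
- Fallback (sets out from 13, comes back at 16): the dienophile is made more electron-poor instead of being heated harder.
- iBu2AlH reduces the enoate of 13 to (2E,7R,8E,10E)-trienol F1, and MnO2 oxidises it to trienal F2.
- The enal dienophile of F2 should cyclise near room temperature through the same endo, chair-tether arrangement to 12-nordrim-6-en-11-al F3.
- NaBH4 gives 12-nordrim-6-en-11-ol F4, and hydrogenation over Pd/C gives 16.

**Step 18.**
- Risk: the addition is reversible, the hindered secondary alkoxide is a weak nucleophile, and the enone can dimerise while it waits.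
- Fallback (sets out from 16 and 26, comes back at 27): the C11–O bond is made by silane reductive etherification, which is irreversible.
- Dess–Martin oxidation of 16 gives 8β-silyloxy 11-aldehyde F5, and TMSCl/imidazole converts 26 into its trimethylsilyl ether F6.
- F5 and F6 with Et3SiH and catalytic TMSOTf (CH2Cl2, −78 °C) give 8β-silyloxy ether F7.
- Aqueous HF in MeCN frees 8β-hydroxy ether F8, and Dess–Martin oxidation gives 27.

**Step 13.**
- Risk: the 8β-TBS ether is axial and syn to the C10 methyl, so its cleavage may be slow enough for loss of the C15 TBDPS ether to set in.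
- Fallback (sets out from 17, comes back at 18): selectivity is moved from the deprotection to the protection.
- Excess HF·pyridine removes both silyl groups to give 11-acetoxy-12-nordrimane-8β,15-diol F9.
- One equivalent of TBDPSCl with imidazole then silylates only the primary C15 hydroxyl, giving 18.

**Further compounds**

F1 | step 9 | (2E,7R,8E,10E)-11-(TBS-oxy)-7-(TBDPS-oxymethyl)-3,7-dimethylundeca-2,8,10-trien-1-ol | OC/C=C(\C)CCC[C@@](C)(CO[Si](c1ccccc1)(c1ccccc1)C(C)(C)C)/C=C/C=C/O[Si](C)(C)C(C)(C)C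
F2 | step 9 | (2E,7R,8E,10E)-11-(TBS-oxy)-7-(TBDPS-oxymethyl)-3,7-dimethylundeca-2,8,10-trienal | O=C/C=C(\C)CCC[C@@](C)(CO[Si](c1ccccc1)(c1ccccc1)C(C)(C)C)/C=C/C=C/O[Si](C)(C)C(C)(C)C
F3 | step 9 | 8β-(TBS-oxy)-15-(TBDPS-oxy)-12-nordrim-6-en-11-al | O=C[C@H]1[C@@H](O[Si](C)(C)C(C)(C)C)C=C[C@H]2[C@](C)(CO[Si](c3ccccc3)(c3ccccc3)C(C)(C)C)CCC[C@]12C
F4 | step 9 | 8β-(TBS-oxy)-15-(TBDPS-oxy)-12-nordrim-6-en-11-ol | OC[C@H]1[C@@H](O[Si](C)(C)C(C)(C)C)C=C[C@H]2[C@](C)(CO[Si](c3ccccc3)(c3ccccc3)C(C)(C)C)CCC[C@]12C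
F5 | step 18 | 8β-(TBS-oxy)-15-(TBDPS-oxy)-12-nordriman-11-al | O=C[C@H]1[C@@H](O[Si](C)(C)C(C)(C)C)CC[C@H]2[C@](C)(CO[Si](c3ccccc3)(c3ccccc3)C(C)(C)C)CCC[C@]12C
F6 | step 18 | 4-tert-butyl 1-methyl (2R,3S)-3-(prop-2-en-1-yl)-2-[(trimethylsilyl)oxy]butanedioate | C[Si](C)(C)O[C@@H](C(=O)OC)[C@H](CC=C)C(=O)OC(C)(C)C
F7 | step 18 | 4-tert-butyl 1-methyl (2R,3S)-2-{[8β-(TBS-oxy)-15-(TBDPS-oxy)-12-nordriman-11-yl]oxy}-3-(prop-2-en-1-yl)butanedioate | CC(C)(C)OC(=O)[C@@H](CC=C)[C@@H](OC[C@H]1[C@@H](O[Si](C)(C)C(C)(C)C)CC[C@H]2[C@](C)(CO[Si](c3ccccc3)(c3ccccc3)C(C)(C)C)CCC[C@]12C)C(=O)OC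
F8 | step 18 | 4-tert-butyl 1-methyl (2R,3S)-2-{[15-(TBDPS-oxy)-8β-hydroxy-12-nordriman-11-yl]oxy}-3-(prop-2-en-1-yl)butanedioate | CC(C)(C)OC(=O)[C@@H](CC=C)[C@@H](OC[C@H]1[C@@H](O)CC[C@H]2[C@](C)(CO[Si](c3ccccc3)(c3ccccc3)C(C)(C)C)CCC[C@]12C)C(=O)OC
F9 | step 13 | 8β,15-dihydroxy-12-nordriman-11-yl acetate | CC(=O)OC[C@H]1[C@@H](O)CC[C@H]2[C@](C)(CO)CCC[C@]12C
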